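**Plan**
1. Cuts, in retrosynthetic order: the five O–benzyl bonds and the chain C=C. Then the C3–C3a bond of the dihydrobenzofuran (retro-semipinacol: C3a returns to the aroyl carbon, which becomes C4 of a chroman). Then both aryl–C(=O) bonds at once. Last, C3–O, C6–vinyl and C2–aryl of a flavanone.
2. Forward: 6-bromochromone (benzene and pyranone rings present) → (S)-flavanone → Heck chain → 2,3-trans-3-hydroxyflavanone → one aryllithium adds to the C4 ketone and to the Weinreb amide → 3-mesylate → 6→5 ring contraction → hydrogenation.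
3. Stereochemistry (target is 2S,3S, trans): C2 comes from a catalytic asymmetric conjugate arylation. The C3–O bond is placed anti to the C2 aryl by substrate control. C3 of the target arises by inversion in the 1,2-shift (trans → trans). C4 is transient, so both of its epimers converge.
4. Enabling feature: in ring O1–C2–C3–C3a–C7a, C3 carries both the fused benzene carbon C3a and an exocyclic aroyl carbon. This α-aryl ketone is the product pattern of a semipinacol shift. Its ring-expanded isomer is a 4-arylflavan-3,4-diol, whose C2 aryl anchors a half-chair with C4–C4a anti to the C3 leaving group.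
5. Second feature: both ArC=O groups carry the same 2,4-dioxygenated ring, so one reagent installs both in one flask.

Key step: step 8

Assumption: the facial sense of the Pd/pyridine-oxazoline catalyst on chromones is taken to follow that known for 3-substituted cyclohexenones, which calls for the (R)-ligand to reach (S)-3; if the sense is the reverse, the (S)-ligand is used and nothing else changes.

Step 1
Reactants: 1 6-bromochromone; 2 [4-(benzyloxy)phenyl]boronic acid
Product: 3 (2S)-2-[4-(benzyloxy)phenyl]-6-bromochroman-4-one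
Conditions: Pd(OCOCF3)2 (5 mol %), (R)-t-BuPyOx (6 mol %), NH4PF6 (30 mol %), H2O (5 equiv), ClCH2CH2Cl, 60 °C
Reagents that add atoms: none
Why: Pd(II)/pyridine-oxazoline-catalysed asymmetric conjugate addition of arylboronic acids to chromones is an established flavanone synthesis, in which the tert-butyl group of the ligand blocks one face of the bound C2=C3 bond and so sets C2 (S), while the Pd(II) cycle leaves the C–Br bond alone.

Step 2
Reactants: 3 (2S)-2-[4-(benzyloxy)phenyl]-6-bromochroman-4-one; 4 N-methoxy-N-methylprop-2-enamide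
Product: 5 (2E)-3-{(2S)-2-[4-(benzyloxy)phenyl]-4-oxochroman-6-yl}-N-methoxy-N-methylprop-2-enamide
Conditions: Pd2(dba)3 (1.5 mol %), P(t-Bu)3·HBF4 (6 mol %), Cy2NMe (1.2 equiv), dioxane, rt → 40 °C
Reagents that add atoms: none
Why: The Mizoroki–Heck reaction of aryl bromides with acrylamides is E-selective near room temperature with this catalyst, and the hindered amine in an aprotic solvent should be too weak to enolize the flavanone, so C2 should be kept.

Step 3
Reactants: 5 (2E)-3-{(2S)-2-[4-(benzyloxy)phenyl]-4-oxochroman-6-yl}-N-methoxy-N-methylprop-2-enamide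
Product: 6 (2E)-3-{(2S)-2-[4-(benzyloxy)phenyl]-4-[(trimethylsilyl)oxy]-2H-chromen-6-yl}-N-methoxy-N-methylprop-2-enamide
Conditions: TMSOTf (1.3 equiv), Et3N (2.5 equiv), CH2Cl2, 0 °C; cold NaHCO3 wash, used crude
Reagents that add atoms: trimethylsilyl trifluoromethanesulfonate C[Si](C)(C)OS(=O)(=O)C(F)(F)F
Why: Soft enolization (silyl triflate plus tertiary amine) gives the silyl enol ether at C3, the only enolizable position, without a free enolate, and thus avoids the E1cB opening of the pyranone to the 2'-hydroxychalcone that would racemize C2.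

Step 4
Reactants: 6 (2E)-3-{(2S)-2-[4-(benzyloxy)phenyl]-4-[(trimethylsilyl)oxy]-2H-chromen-6-yl}-N-methoxy-N-methylprop-2-enamide
Product: 8 (2E)-3-{(2R,3R)-2-[4-(benzyloxy)phenyl]-3-hydroxy-4-oxochroman-6-yl}-N-methoxy-N-methylprop-2-enamide, via silyloxy epoxide 7 (not isolated)
Conditions: DMDO (acetone solution, 1.1 equiv), CH2Cl2, −40 → 0 °C; then cat. aq HCl, THF, 0 °C
Reagents that add atoms: dimethyldioxirane CC1(C)OO1
Why: In this Rubottom oxidation the dioxirane should attack the electron-rich C3=C4 enol ether (not the acrylamide) from the face anti to the C2 aryl, and acid collapse of 7 should give the 2,3-trans (3R) ketol, the known outcome for flavanone enol derivatives and also the more stable diequatorial isomer.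

Step 5
Reactants: 9 4-bromobenzene-1,3-diol
Product: 10 2,4-bis(benzyloxy)-1-bromobenzene
Conditions: BnBr (2.2 equiv), K2CO3, DMF, rt
Reagents that add atoms: benzyl bromide BrCc1ccccc1
Why: Williamson ether synthesis on both phenols is routine and gives a protecting group that falls in the last step together with the alkene reduction.

Step 6
Reactants: 8 (2E)-3-{(2R,3R)-2-[4-(benzyloxy)phenyl]-3-hydroxy-4-oxochroman-6-yl}-N-methoxy-N-methylprop-2-enamide; 10 2,4-bis(benzyloxy)-1-bromobenzene
Product: 12 (2E)-1-[2,4-bis(benzyloxy)phenyl]-3-{(2R,3R,4S)-4-[2,4-bis(benzyloxy)phenyl]-2-[4-(benzyloxy)phenyl]-3,4-dihydroxychroman-6-yl}prop-2-en-1-one, via aryllithium 11 (not isolated)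
Conditions: 10 (4.0 equiv), n-BuLi (3.9 equiv), THF, −78 °C; then 8, THF, −78 → −40 °C; sat. aq NH4Cl; Et3N-deactivated silica
Reagents that add atoms: n-butyllithium [Li]CCCC (supplies only the lithium of 11)
Why: After Br/Li exchange the first equivalent of 11 deprotonates C3–OH, the second adds 1,2 to the C4 ketone (a known addition for 3-oxygenated flavan-4-ones) and the third turns the unsaturated Weinreb amide into the enone (Weinreb ketone synthesis); equatorial attack should favour the 4S carbinol (C4 aryl cis to C2 aryl, the two OH groups cis), but the C4 configuration is erased in step 8.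

Step 7
Reactants: 12 (2E)-1-[2,4-bis(benzyloxy)phenyl]-3-{(2R,3R,4S)-4-[2,4-bis(benzyloxy)phenyl]-2-[4-(benzyloxy)phenyl]-3,4-dihydroxychroman-6-yl}prop-2-en-1-one
Product: 13 (2R,3R,4S)-4-[2,4-bis(benzyloxy)phenyl]-2-[4-(benzyloxy)phenyl]-6-{(1E)-3-[2,4-bis(benzyloxy)phenyl]-3-oxoprop-1-en-1-yl}-4-hydroxychroman-3-yl methanesulfonate
Conditions: MsCl (1.3 equiv), Et3N (3 equiv), CH2Cl2, −20 → 0 °C; NaHCO3 wash, no chromatography
Reagents that add atoms: methanesulfonyl chloride CS(=O)(=O)Cl
Why: Mesylation through sulfene should pick the secondary C3–OH over the tertiary, doubly benzylic C4–OH on steric grounds, and it leaves the C3–O bond, and hence the 3R configuration, untouched.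

Step 8
Reactants: 13 (2R,3R,4S)-4-[2,4-bis(benzyloxy)phenyl]-2-[4-(benzyloxy)phenyl]-6-{(1E)-3-[2,4-bis(benzyloxy)phenyl]-3-oxoprop-1-en-1-yl}-4-hydroxychroman-3-yl methanesulfonate
Product: 15 (2E)-1-[2,4-bis(benzyloxy)phenyl]-3-{(2S,3S)-3-[2,4-bis(benzyloxy)benzoyl]-2-[4-(benzyloxy)phenyl]-2,3-dihydro-1-benzofuran-5-yl}prop-2-en-1-one, via aluminium alkoxide 14 (not isolated)
Conditions: Et3Al (3 equiv, hexanes), CH2Cl2, −78 → 0 °C; aq Rochelle salt
Reagents that add atoms: triethylaluminium CC[Al](CC)CC (supplies only the Et2Al group of 14)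
Why: Proposed new method: Et3Al deprotonates the tertiary C4–OH (loss of ethane) to aluminium alkoxide 14 and excess Et3Al binds the mesylate, whereupon the C4–C4a σ bond, antiperiplanar to the equatorial C3–OMs bond in the half-chair that keeps the C2 aryl group equatorial, shifts from C4 to C3 as C4–O becomes the aroyl C=O (push–pull semipinacol shift). The closest known reaction types are the organoaluminium-promoted, stereospecific 1,2-aryl shift of β-mesyloxy alcohols and the iodine(III)- or thallium(III)-induced contraction of flavanones to trans-2-aryl-2,3-dihydrobenzofuran-3-carboxylates, in which the same fused carbon C4a migrates to C3; new is the substrate class, a 4-arylchroman-3,4-diol 3-sulfonate, which delivers the aryl ketone itself. The ring O1–C2–C3–C3a–C7a is closed not by cyclization but by this suprafacial 1,2-shift, a 6→5 ring contraction in which C4 is extruded as the exocyclic carbonyl carbon. C3 is set by inversion at the mesylate carbon, so that the 2,3-trans (3R) mesylate gives the 2,3-trans (3S) ketone, which is also the more stable epimer; C2 is not touched, and C4 becomes sp2, so that both C4 epimers of 13 converge. The step needs migration of ring A rather than of the more electron-rich exocyclic aryl group, and it must outrun oxirane closure, the O1 shift from C2 and ionization at C4. In the 4S epimer OH and OMs are cis (no oxirane) and the exocyclic aryl is anti to C3–OMs only in the flipped conformer with the C2 and C4 aryl groups 1,3-diaxial, in the 4R epimer that aryl is cis to OMs and cannot migrate, the alkoxide push favours C4a over O1, and the strong O–Al bond holds the C4 oxygen.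

Step 9
Reactants: 15 (2E)-1-[2,4-bis(benzyloxy)phenyl]-3-{(2S,3S)-3-[2,4-bis(benzyloxy)benzoyl]-2-[4-(benzyloxy)phenyl]-2,3-dihydro-1-benzofuran-5-yl}prop-2-en-1-one
Product: 16 1-(2,4-dihydroxyphenyl)-3-[(2S,3S)-3-(2,4-dihydroxybenzoyl)-2-(4-hydroxyphenyl)-2,3-dihydro-1-benzofuran-5-yl]propan-1-one (target)
Conditions: H2 (1 atm), 10 % Pd/C, EtOAc–MeOH, rt, stopped after uptake of 6 equiv H2
Reagents that add atoms: none
Why: Heterogeneous hydrogenation should saturate the chalcone C=C and cleave the five primary benzyl aryl ethers faster than the secondary, cyclic C2–O1 bond or the electron-rich aryl ketones, as in the debenzylation of benzylated flavans and chalcones, and the neutral medium leaves C2 and C3 as set.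

**Compound list**
1 | 6-bromochromone | O=c1ccoc2ccc(Br)cc12 | starting material
2 | [4-(benzyloxy)phenyl]boronic acid | OB(O)c1ccc(OCc2ccccc2)cc1 | starting material
3 | (2S)-2-[4-(benzyloxy)phenyl]-6-bromochroman-4-one | O=C1C[C@@H](c2ccc(OCc3ccccc3)cc2)Oc2ccc(Br)cc21 | intermediate
4 | N-methoxy-N-methylprop-2-enamide | C=CC(=O)N(C)OC | starting material
5 | (2E)-3-{(2S)-2-[4-(benzyloxy)phenyl]-4-oxochroman-6-yl}-N-methoxy-N-methylprop-2-enamide | O=C1C[C@@H](c2ccc(OCc3ccccc3)cc2)Oc2ccc(/C=C/C(=O)N(C)OC)cc21 | intermediate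
6 | (2S)-4-trimethylsilyloxy-2H-chromene (silyl enol ether of 5) | C[Si](C)(C)OC1=C[C@@H](c2ccc(OCc3ccccc3)cc2)Oc2ccc(/C=C/C(=O)N(C)OC)cc21 | intermediate
7 | 3,4-epoxide of 6, oxirane oxygen trans to the C2 aryl group (not isolated) | C[Si](C)(C)O[C@@]12O[C@@H]1[C@@H](c1ccc(OCc3ccccc3)cc1)Oc1ccc(/C=C/C(=O)N(C)OC)cc12 | intermediate
8 | (2E)-3-{(2R,3R)-2-[4-(benzyloxy)phenyl]-3-hydroxy-4-oxochroman-6-yl}-N-methoxy-N-methylprop-2-enamide | O=C1[C@H](O)[C@@H](c2ccc(OCc3ccccc3)cc2)Oc2ccc(/C=C/C(=O)N(C)OC)cc21 | intermediate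
9 | 4-bromobenzene-1,3-diol | Oc1ccc(Br)c(O)c1 | starting material
10 | 2,4-bis(benzyloxy)-1-bromobenzene | Brc1ccc(OCc2ccccc2)cc1OCc1ccccc1 | intermediate
11 | [2,4-bis(benzyloxy)phenyl]lithium (not isolated) | [Li]c1ccc(OCc2ccccc2)cc1OCc1ccccc1 | intermediate
12 | (2R,3R,4S)-4-aryl-chroman-3,4-diol with the enone chain at C6 (C4 aryl cis to C2 aryl, 3-OH and 4-OH cis) | O[C@]1(c2ccc(OCc3ccccc3)cc2OCc2ccccc2)[C@H](O)[C@@H](c2ccc(OCc3ccccc3)cc2)Oc2ccc(/C=C/C(=O)c3ccc(OCc4ccccc4)cc3OCc3ccccc3)cc21 | intermediate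
13 | 3-O-methanesulfonate of 12, (2R,3R,4S) | O[C@]1(c2ccc(OCc3ccccc3)cc2OCc2ccccc2)[C@H](OS(C)(=O)=O)[C@@H](c2ccc(OCc3ccccc3)cc2)Oc2ccc(/C=C/C(=O)c3ccc(OCc4ccccc4)cc3OCc3ccccc3)cc21 | intermediate
14 | diethylaluminium C4-alkoxide of 13 (not isolated) | CC[Al](CC)O[C@]1(c2ccc(OCc3ccccc3)cc2OCc2ccccc2)[C@H](OS(C)(=O)=O)[C@@H](c2ccc(OCc3ccccc3)cc2)Oc2ccc(/C=C/C(=O)c3ccc(OCc4ccccc4)cc3OCc3ccccc3)cc21 | intermediate
15 | (2E)-1-[2,4-bis(benzyloxy)phenyl]-3-{(2S,3S)-3-[2,4-bis(benzyloxy)benzoyl]-2-[4-(benzyloxy)phenyl]-2,3-dihydro-1-benzofuran-5-yl}prop-2-en-1-one | O=C(/C=C/c1ccc2c(c1)[C@H](C(=O)c1ccc(OCc3ccccc3)cc1OCc1ccccc1)[C@@H](c1ccc(OCc3ccccc3)cc1)O2)c1ccc(OCc2ccccc2)cc1OCc1ccccc1 | intermediate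
16 | 1-(2,4-dihydroxyphenyl)-3-[(2S,3S)-3-(2,4-dihydroxybenzoyl)-2-(4-hydroxyphenyl)-2,3-dihydro-1-benzofuran-5-yl]propan-1-one | O=C(CCc1ccc2c(c1)[C@H](C(=O)c1ccc(O)cc1O)[C@@H](c1ccc(O)cc1)O2)c1ccc(O)cc1O | target

**Count**
Total steps: 9.
Longest linear sequence: 8 (steps 1, 2, 3, 4, 6, 7, 8, 9 from 6-bromochromone). Step 5 is a one-step side branch.

**Steps most likely to fail**

1. Step 8 (Proposed new method).
- Risk: the shift may take another course. Possibilities are migration of the exocyclic electron-rich aryl group, loss of the C4 oxygen followed by a hydride shift from C3, and elimination to an enol mesylate.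
- Fallback with known chemistry, from 5 back to 15. Flavanone 5 is submitted to the established hypervalent-iodine ring contraction of flavanones (PhI(OAc)2, HC(OMe)3, H2SO4, rt). There iodine(III) is taken up at C3 anti to the C2 aryl and ring A shifts from C4 to C3, which should give the trans methyl 2,3-dihydrobenzofuran-3-carboxylate F1.
- Aminolysis (MeNH(OMe)·HCl, i-PrMgCl, THF, −20 °C) should give the bis(N-methoxy-N-methyl)amide F2. Two equivalents of 11 (THF, −78 °C) then turn both amide groups into aryl ketones, which is 15.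

2. Step 6.
- Risk: deprotonation at C3 with opening of the pyranone ring, incomplete addition to the hindered ketone, or acid-triggered loss of the C4 hydroxyl on work-up.
- Fallback, from 5 back to 12: both oxygens are introduced after the aryl group instead of before it. Addition of 11 (2.5 equiv, THF, −78 °C) to the non-hydroxylated flavanone 5 should give the tertiary 4-arylchroman-4-ol F3.
- PPTS (CH2Cl2, rt) dehydrates it to the (2S)-2,4-diaryl-2H-chromene F4. Syn-dihydroxylation of the electron-rich C3=C4 bond anti to the C2 aryl (cat. OsO4, NMO, acetone–H2O) should then give the 3,4-cis-diol 12. This path also bypasses steps 3 and 4.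

3. Step 9.
- Risk: over-reduction, that is hydrogenolysis of the benzylic C2–O1 bond of the dihydrobenzofuran or reduction of an aryl ketone before the last benzyl ether has fallen.
- Fallback, from 15 back to 16: reduction and deprotection are separated and no hydrogenolysis is used. Conjugate reduction of the enone with [(Ph3P)CuH]6 (toluene, rt) should give the saturated pentabenzyl ether F5. Lewis-acid debenzylation with a cation scavenger (BCl3, pentamethylbenzene, CH2Cl2, −78 °C) should then give 16.

**Further compounds**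
F1 | step 8 | methyl (2S,3S)-2-[4-(benzyloxy)phenyl]-5-{(1E)-3-[methoxy(methyl)amino]-3-oxoprop-1-en-1-yl}-2,3-dihydro-1-benzofuran-3-carboxylate | CON(C)C(=O)/C=C/c1ccc2c(c1)[C@H](C(=O)OC)[C@@H](c1ccc(OCc3ccccc3)cc1)O2
F2 | step 8 | (2S,3S)-2-[4-(benzyloxy)phenyl]-N-methoxy-5-{(1E)-3-[methoxy(methyl)amino]-3-oxoprop-1-en-1-yl}-N-methyl-2,3-dihydro-1-benzofuran-3-carboxamide | CON(C)C(=O)/C=C/c1ccc2c(c1)[C@H](C(=O)N(C)OC)[C@@H](c1ccc(OCc3ccccc3)cc1)O2
F3 | step 6 | (2E)-1-[2,4-bis(benzyloxy)phenyl]-3-{(2S)-4-[2,4-bis(benzyloxy)phenyl]-2-[4-(benzyloxy)phenyl]-4-hydroxychroman-6-yl}prop-2-en-1-one (C4 configuration of no consequence) | OC1(c2ccc(OCc3ccccc3)cc2OCc2ccccc2)C[C@@H](c2ccc(OCc3ccccc3)cc2)Oc2ccc(/C=C/C(=O)c3ccc(OCc4ccccc4)cc3OCc3ccccc3)cc21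
F4 | step 6 | (2E)-1-[2,4-bis(benzyloxy)phenyl]-3-{(2S)-4-[2,4-bis(benzyloxy)phenyl]-2-[4-(benzyloxy)phenyl]-2H-chromen-6-yl}prop-2-en-1-one | O=C(/C=C/c1ccc2c(c1)C(c1ccc(OCc3ccccc3)cc1OCc1ccccc1)=C[C@@H](c1ccc(OCc3ccccc3)cc1)O2)c1ccc(OCc2ccccc2)cc1OCc1ccccc1
F5 | step 9 | 1-[2,4-bis(benzyloxy)phenyl]-3-{(2S,3S)-3-[2,4-bis(benzyloxy)benzoyl]-2-[4-(benzyloxy)phenyl]-2,3-dihydro-1-benzofuran-5-yl}propan-1-one | O=C(CCc1ccc2c(c1)[C@H](C(=O)c1ccc(OCc3ccccc3)cc1OCc1ccccc1)[C@@H](c1ccc(OCc3ccccc3)cc1)O2)c1ccc(OCc2ccccc2)cc1OCc1ccccc1
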